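**Proposed synthesis of CNP0372467.1 (13) from (R)-carvone: ring A closed by an iron-hydride Giese cyclisation**

Atom locants follow drimane numbering in each half: ring A is C1–C5 plus C10, ring B is C5–C10, and C11/C11' are the bridge carbons. Compound numbers are those of the steps below.

## Analysis of the target

1. The target 13 is a C30H50 hydrocarbon made of two identical trans-fused decalin halves whose C9 carbons are tied together by the ethano bridge C11–C11'.
2. Each half carries a gem-dimethyl group at C4, an angular methyl at C10, a methyl at C8 and a tetrasubstituted C8=C9 double bond.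
3. There are four stereocentres, C5, C10, C5' and C10', all S: within a half the C10 methyl and the C5 hydrogen are trans across the ring fusion, and the two halves are homochiral, so the molecule is C2-symmetric and not meso.
4. The only functional groups are the two tetrasubstituted alkenes; they tolerate base and reducing agents, but acid can move them to the C7 or exocyclic positions or trigger a cation–olefin cyclisation across the bridge, and they are prone to allylic autoxidation.
5. The difficulty is that no heteroatom survives: every handle used for bond formation must be deleted without trace, the alkene must end up at C8=C9 and nowhere else, and the congested run C4 (quaternary)–C5–C10 (quaternary stereocentre)–C9 has to be built twice.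
6. The bridge joins two carbons that each sit between a quaternary centre and a methyl-bearing alkene carbon, so the joining reaction has to tolerate severe crowding.
7. The symmetry allows one enantiopure half to be made once and dimerised through a two-carbon linchpin.
8. The plan rests on the fact that ring B is already present in (R)-carvone (1): its methyl-substituted enone is C8-methyl/C7=C8/C9=O, its stereocentre is C5 in the right sense, and its isopropenyl group is C4 with one methyl and a CH2 that becomes the other. Only C1–C3 and the C10 methyl are missing, and both can be attached at the one enolisable α'-carbon of 1, which is C10.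

## Retrosynthetic reasoning

**13 ⇒ 12 (unsaturation added at C11–C11').** The saturated bridge is traced back to the (E)-alkene of triene 12. No bond is cut here. The gain is that the two hindered C9–C11 bonds become sp2–sp2 bonds that cross-coupling can form. The forward step must saturate one disubstituted alkene beside two tetrasubstituted ones under neutral conditions, which a concerted, metal-free hydrogen transfer does on steric grounds alone.

**12 ⇒ 2 × 9 + 10 (both C9–C11 bonds).** These are the only cuts that return two identical halves and a symmetric two-carbon piece. Cutting C11–C11' instead would require one extra carbon to be installed at the hindered C9 of each half. The forward reaction is a two-fold palladium-catalysed coupling of enol triflate 9 with bis-stannane 10, which passes through the monocoupled stannane 11.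

**9 ⇒ 7 (C9–O bond and the C2–S bond, via 8).** The triflate oxygen is the carbonyl oxygen of 1. Dissolving-metal reduction of enone 7 gives enolate 8 with its double bond at C8=C9, exactly where the target has it. Because C10 is quaternary, no other enolate can exist. The same electrons cleave the C2–S bond. The alkene position of 13 is therefore encoded by the enone and never depends on an elimination.

**7 ⇒ 6 (C3–C4 bond, the key cut).** C4 is quaternary and adjacent to C5, and a radical addition tolerates that crowding. The radical can be generated at C4 from the isopropenyl group that 1 supplies, and the same hydrogen transfer turns the CH2 into the second C4 methyl. The acceptor must be electron-poor at C3, hence a sulfone on C2 that leaves no trace. Cutting C1–C10 instead would create the quaternary stereocentre during ring closure, and cutting C4–C5 would give up the carvone stereocentre. The forward reaction must deliver hydrogen to the right alkene in 6 and close in the 6-endo sense.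

**6 ⇒ 3 + 4 (C1–C10 bond, via 5).** The three-carbon arm C1–C3 with its sulfone is attached as the allylic bromide 4 to the fully substituted dienolate 5. The forward step sets the C10 stereocentre by approach anti to the C5 substituent.

**3 ⇒ 1 (C10–CH3 bond, via 2).** The methyl is put on first through dienolate 2 with a methyl electrophile. The order matters: the large arm then enters anti to the isopropenyl group and the methyl is left cis to it, as the trans-decalin demands.

## Alternatives that were turned down

**Alternative 1:** The disconnection cuts both C1–C10 bonds and traces each ring B back to a benzene ring, so that the chain C9–C11–C11'–C9' is present from the outset as a bibenzyl. The key step would give the bis-amide A1 from the bibenzyl bis-benzamide A2. Dissolving-metal (Birch) reduction of both rings produces two C10 amide enolates, and each displaces its tethered primary chloride, which closes both rings A under control of the prolinol-ether auxiliaries.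
- For it: the route is two-directional, needs no late joining of halves, places the C8=C9 alkenes directly, and sets both C10 centres by reagent control in one operation. On these points it is stronger than the chosen route.
- Against it: C10 of A1 carries a tertiary carboxamide where 13 needs a methyl. Reducing a neopentyl amide to CH3 takes several steps at the most hindered site, twice.
- The C5=C6 alkenes must then be hydrogenated from the α-face only, without touching C8=C9, twice.
- A2 consists of two 1,2,3,4-tetrasubstituted benzene rings, whose assembly is likely to cost more steps than the whole chosen route.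
- Both ortho positions of each benzamide are substituted, which twists the amide and weakens the enolate-geometry control the auxiliary relies on. Two independent inductions multiply any leakage into meso material.
- In its place the chosen route installs the C10 methyl as a methyl, takes C5 from 1, and obtains the trans fusion by construction.

**Alternative 2:** The disconnection cuts both C6–C7 bonds; ring A is a preformed methylenecyclohexane and ring B is closed last. The key step would give the bis-decalone A3 from the bis(iodomethyl ketone) A4. A tin hydride radical chain generates the two C7 α-keto radicals, these add 6-endo to the exocyclic methylene carbons C6, and hydrogen transfer to the tertiary C5 radicals sets the ring fusions.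
- For it: the bridge, the gem-dimethyl groups and the C10 methyls are in place before the key step. The electrophilic radical and the electron-rich 1,1-disubstituted alkene are polarity-matched, and attack at the unsubstituted terminus makes the 6-endo mode dependable. On convergence it is at least as strong as the chosen route.
- Against it: C5 is created by kinetic hydrogen delivery to a tertiary radical, controlled only by shielding from the axial methyls, and it has to succeed twice.
- A3 has a C8 ketone and a C9 hydrogen, so methyl addition and dehydration toward C9 are still needed. That elimination can also give the C7 and exocyclic alkenes, and with two sites the isomeric hydrocarbons would be hard to separate.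
- A4 needs vicinal C9/C10 stereocentres, one of them quaternary, on a cyclohexane without functional handles, and the C9 centres are destroyed afterwards.
- In its place the chosen route fixes the alkene through the only possible enolate 8 and inherits the ring fusion from centres set before cyclisation.

**Alternative 3:** The disconnection cuts ring A across C1–C10 and C4–C5 as a [4+2] retron. The key step would give the cis-fused enedione A5 from diene A6 and quinone A7 under a chiral cationic oxazaborolidine Lewis acid.
- For it: one catalytic step from two achiral commodity compounds builds ring A, both quaternary carbons and both stereocentres, and either enantiomer is accessible. This is clearly shorter to the bicyclic skeleton than the three steps of the chosen route.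
- Against it: A6 carries two methyls on the terminus that must bond to C5. One is necessarily cis on the diene, which disfavours the s-cis conformer and leaves the diene sluggish and open to cationic oligomerisation by the Lewis acid.
- The suprafacial addition gives the cis fusion, so C5 must be epimerised through the C6 enol, and with an angular methyl next to a gem-dimethyl group the equilibrium is not clearly on the trans side.
- A5 has two surplus functions: the C6 carbonyl must be removed beside the C9 enone, and C2=C3 must be saturated without touching C7=C8.
- In its place the chosen route starts from 1, which already has exactly the oxidation pattern needed, and gets the trans fusion by construction, at the price of a stoichiometric chiral-pool starting material.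

Key step: step 3

Assumption: 4 is treated as a purchasable reagent and 1 as enantiopure; any residual enantiomer of 1 would surface after step 5 as the meso diastereomer of 12.

## Route

Step 1
Reactants: 1 (R)-(−)-carvone
Product: 3 (5R,6S)-2,6-dimethyl-5-(prop-1-en-2-yl)cyclohex-2-en-1-one (trans-6-methylcarvone as the main C6 epimer), via lithium dienolate 2 (not isolated)
Conditions: LiN(iPr)2 (1.1 equiv), THF, −78 °C; MeI, −78 → 0 °C
Reagents that add atoms: iodomethane, CI
Why: Kinetic α'-deprotonation of the enone at C10 gives the cross-conjugated dienolate 2, and enolate methylation installs the C10 methyl. The new centre is formed mainly trans to the isopropenyl group but is irrelevant, because step 2 makes it planar again.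

Step 2
Reactants: 3 (5R,6S)-2,6-dimethyl-5-(prop-1-en-2-yl)cyclohex-2-en-1-one; 4 2-(phenylsulfonyl)allyl bromide
Product: 6 (5S,6S)-2,6-dimethyl-6-[2-(phenylsulfonyl)prop-2-en-1-yl]-5-(prop-1-en-2-yl)cyclohex-2-en-1-one, via lithium dienolate 5 (not isolated)
Conditions: LiN(iPr)2 (1.1 equiv), THF, −78 → 0 °C; 4, −78 → −20 °C; cold NH4Cl quench
Reagents that add atoms: none
Why: Enolate alkylation of the tetrasubstituted dienolate 5 at C10; direct SN2 and SN2' (addition–elimination) attack on 4 give the same 2-sulfonylallyl unit. The electrophile should enter anti to the neighbouring C5 isopropenyl group, so the arm ends up trans to it and the methyl cis, which sets C10 (S). C5 is unchanged in space and is S in 6 only because C10 now outranks the isopropenyl carbon.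

Step 3
Reactants: 6 (5S,6S)-2,6-dimethyl-6-[2-(phenylsulfonyl)prop-2-en-1-yl]-5-(prop-1-en-2-yl)cyclohex-2-en-1-one
Product: 7 (4aS,7S,8aS)-2,5,5,8a-tetramethyl-7-(phenylsulfonyl)-4a,5,6,7,8,8a-hexahydronaphthalen-1(4H)-one
Conditions: Fe(acac)3 (0.3 equiv), PhSiH3 (2.5 equiv), EtOH/HOCH2CH2OH (5:1), 0.02 M, 60 °C
Reagents that add atoms: none
Why: An iron hydride formed from Fe(acac)3 (trivalent iron), PhSiH3 and ethanol transfers a hydrogen atom to the terminal CH2 of the isopropenyl group in the Markovnikov sense, which turns that carbon into the second C4 methyl and leaves a tertiary radical at C4. This nucleophilic radical adds to the unsubstituted, electron-poor terminus C3 of the vinyl sulfone to form C3–C4, and the resulting α-sulfonyl radical at C2 is reduced by divalent iron and protonated by the solvent, which returns trivalent iron. The closest known reaction type is the iron-hydride hydrogen-atom-transfer reductive olefin coupling (a Mukaiyama-type hydrofunctionalisation run as a Giese addition), here in its intramolecular form. Ring A (C4, C5, C10, C1, C2, C3) closes in the 6-endo-trig mode; the 5-exo alternative would require attack at the substituted, polarity-mismatched C2 and would leave a primary radical. The trans ring fusion is inherited, not created: C5 and C10 already hold the two reacting arms trans and diequatorial with the C10 methyl axial, so a chair-like closure can only give the trans-decalin. The one new stereocentre, C2, is set in the final protonation, should favour the equatorial sulfone drawn for 7, and is of no consequence because step 4 removes it. The step needs chemoselective hydrogen-atom transfer to the isopropenyl group over the enone and the vinyl sulfone: the isopropenyl group is the only electron-rich, unhindered 1,1-disubstituted alkene, and a radical formed at C4 has no other partner because the enone carbon C7 could only be reached through a four-membered ring. High dilution and the pre-organised diequatorial conformer favour closure over simple reduction of the C4 radical.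

Step 4
Reactants: 7 (4aS,7S,8aS)-2,5,5,8a-tetramethyl-7-(phenylsulfonyl)-4a,5,6,7,8,8a-hexahydronaphthalen-1(4H)-one
Product: 9 (4aS,8aS)-2,5,5,8a-tetramethyl-3,4,4a,5,6,7,8,8a-octahydronaphthalen-1-yl trifluoromethanesulfonate, via lithium enolate 8 (not isolated)
Conditions: Li (4.5 equiv), t-BuOH (2 equiv), NH3(l)/THF, −78 °C; NH3 evaporated; PhNTf2 (2.5 equiv), THF, 0 °C → rt
Reagents that add atoms: N-phenylbis(trifluoromethanesulfonimide), O=S(=O)(N(c1ccccc1)S(=O)(=O)C(F)(F)F)C(F)(F)F
Why: Dissolving-metal reduction of the enone gives the C8=C9 enolate 8 regiospecifically (C10 is quaternary, so no other enolate can form), and the same conditions cleave the C2–S bond by reductive desulfonylation. O-Triflation of 8 then fixes the future C8=C9 alkene as the enol triflate. No stereocentre is formed; C5 and C10 are not enolisable.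

Step 5
Reactants: 9 (4aS,8aS)-2,5,5,8a-tetramethyl-3,4,4a,5,6,7,8,8a-octahydronaphthalen-1-yl trifluoromethanesulfonate (2.2 equiv); 10 (E)-1,2-bis(tributylstannyl)ethene
Product: 12 (E)-1,2-bis[(4aS,8aS)-2,5,5,8a-tetramethyl-3,4,4a,5,6,7,8,8a-octahydronaphthalen-1-yl]ethene, via monocoupled vinylstannane 11 (not isolated)
Conditions: Pd(PPh3)4 (10 mol %), CuCl, LiCl, DMSO, 60 °C
Reagents that add atoms: none
Why: Two-fold Stille coupling of the vinyl triflate with the bis-stannane forms both C9–C11 bonds. Copper chloride and lithium chloride speed up tin-to-palladium transfer, which is the slow step for a triflate flanked by C10 and the C8 methyl. The (E) geometry of 10 is retained and no stereocentre is touched.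

Step 6
Reactants: 12 (E)-1,2-bis[(4aS,8aS)-2,5,5,8a-tetramethyl-3,4,4a,5,6,7,8,8a-octahydronaphthalen-1-yl]ethene
Product: 13 1,2-bis[(4aS,8aS)-2,5,5,8a-tetramethyl-3,4,4a,5,6,7,8,8a-octahydronaphthalen-1-yl]ethane (the target)
Conditions: 2-nitrobenzenesulfonylhydrazide (excess, in portions), Et3N, THF, rt
Reagents that add atoms: none
Why: Diimide reduction by concerted syn transfer of two hydrogens; the rate falls steeply with alkene substitution, so the disubstituted C11=C11' bond is saturated while the tetrasubstituted C8=C9 bonds stay untouched. The conditions are neutral and metal-free, so the alkenes cannot migrate.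

## Compound list

1 | (R)-(−)-carvone, (5R)-2-methyl-5-(prop-1-en-2-yl)cyclohex-2-en-1-one | CC1=CC[C@@H](C(C)=C)CC1=O | starting material
2 | lithium (3R)-6-methyl-3-(prop-1-en-2-yl)cyclohexa-1,5-dien-1-olate (cross-conjugated dienolate of 1) | CC1=CC[C@@H](C(C)=C)C=C1[O-].[Li+] | intermediate (not isolated)
3 | (5R,6S)-2,6-dimethyl-5-(prop-1-en-2-yl)cyclohex-2-en-1-one (trans-6-methylcarvone; used together with its 6R epimer) | O=C1C(C)=CC[C@@H](C(C)=C)[C@@H]1C | intermediate
4 | 2-(phenylsulfonyl)allyl bromide, [(3-bromoprop-1-en-2-yl)sulfonyl]benzene | C=C(CBr)S(=O)(=O)c1ccccc1 | starting material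
5 | lithium (3S)-2,6-dimethyl-3-(prop-1-en-2-yl)cyclohexa-1,5-dien-1-olate (dienolate of 3) | CC1=CC[C@@H](C(C)=C)C(C)=C1[O-].[Li+] | intermediate (not isolated)
6 | (5S,6S)-2,6-dimethyl-6-[2-(phenylsulfonyl)prop-2-en-1-yl]-5-(prop-1-en-2-yl)cyclohex-2-en-1-one | O=C1C(C)=CC[C@@H](C(C)=C)[C@]1(C)CC(=C)S(=O)(=O)c1ccccc1 | intermediate
7 | (4aS,7S,8aS)-2,5,5,8a-tetramethyl-7-(phenylsulfonyl)-4a,5,6,7,8,8a-hexahydronaphthalen-1(4H)-one (trans-fused) | O=C1C(C)=CC[C@H]2C(C)(C)C[C@H](S(=O)(=O)c3ccccc3)C[C@]12C | intermediate
8 | lithium (4aS,8aS)-2,5,5,8a-tetramethyl-3,4,4a,5,6,7,8,8a-octahydronaphthalen-1-olate | CC1=C([O-])[C@@]2(C)CCCC(C)(C)[C@@H]2CC1.[Li+] | intermediate (not isolated)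
9 | (4aS,8aS)-2,5,5,8a-tetramethyl-3,4,4a,5,6,7,8,8a-octahydronaphthalen-1-yl trifluoromethanesulfonate | CC1=C(OS(=O)(=O)C(F)(F)F)[C@@]2(C)CCCC(C)(C)[C@@H]2CC1 | intermediate
10 | (E)-1,2-bis(tributylstannyl)ethene | CCCC[Sn](CCCC)(CCCC)/C=C/[Sn](CCCC)(CCCC)CCCC | starting material
11 | tributyl{(E)-2-[(4aS,8aS)-2,5,5,8a-tetramethyl-3,4,4a,5,6,7,8,8a-octahydronaphthalen-1-yl]ethenyl}stannane | CC1=C(/C=C/[Sn](CCCC)(CCCC)CCCC)[C@@]2(C)CCCC(C)(C)[C@@H]2CC1 | intermediate (not isolated)
12 | (E)-1,2-bis[(4aS,8aS)-2,5,5,8a-tetramethyl-3,4,4a,5,6,7,8,8a-octahydronaphthalen-1-yl]ethene | CC1=C(/C=C/C2=C(C)CC[C@H]3C(C)(C)CCC[C@]23C)[C@@]2(C)CCCC(C)(C)[C@@H]2CC1 | intermediate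
13 | 1,2-bis[(4aS,8aS)-2,5,5,8a-tetramethyl-3,4,4a,5,6,7,8,8a-octahydronaphthalen-1-yl]ethane | CC1=C(CCC2=C(C)CC[C@H]3C(C)(C)CCC[C@]23C)[C@@]2(C)CCCC(C)(C)[C@@H]2CC1 | target

## Step count and least certain steps

Total step count: 6. Longest linear sequence: 6 steps from 1.

**Step 3 (key step).** Hydrogen-atom transfer to the enone or the vinyl sulfone instead of the isopropenyl group is the most likely failure, and it would end in plain conjugate reduction. The C4 radical may also be reduced before it closes. Three alkenes compete for the hydride, and the closure forms a bond to a quaternary carbon. Fallback: from 6, Markovnikov addition of HBr (AcOH, 0 °C) to the isopropenyl group gives the tertiary bromide (5R,6S)-5-(2-bromopropan-2-yl)-2,6-dimethyl-6-[2-(phenylsulfonyl)prop-2-en-1-yl]cyclohex-2-en-1-one F1. Slow addition of Bu3SnH with AIBN in benzene at 80 °C then generates the same C4 radical by bromine abstraction, with no hydride competing for the acceptor alkenes, and the tin hydride Giese cyclisation returns to the route at 7.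

**Step 2.** Erosion of facial selectivity, addition of a second enolate to the vinyl sulfone of the product, or base-induced shift of the 2-sulfonylallyl double bond into the internal position may occur, because both 4 and 6 are strong Michael acceptors in a basic medium. Fallback: from 3, the same enolate is alkylated with 2,3-dibromopropene, which is not a Michael acceptor, to give (5S,6S)-6-(2-bromoprop-2-en-1-yl)-2,6-dimethyl-5-(prop-1-en-2-yl)cyclohex-2-en-1-one F2. CuI-catalysed coupling of the vinyl bromide with PhSO2Na (L-proline sodium salt, DMSO, 90 °C) then installs the sulfone and returns to the route at 6.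

**Step 4.** Incomplete O-triflation is the main risk, because the lithium alkoxide and sulfinate by-products of the reduction consume the triflating agent; enolate 8 may also be protonated while the ammonia is removed. Fallback: from 7, the reduction is quenched with NH4Cl and the saturated ketone (2R,4aS,8aS)-2,5,5,8a-tetramethyloctahydronaphthalen-1(2H)-one F3 is isolated. Its only enolisable position is C8, so deprotonation with KN(SiMe3)2 in THF and trapping with N-(5-chloropyridin-2-yl)bis(trifluoromethanesulfonimide) returns to the route at 9.

**Step 5.** Slow transfer of the vinyl group from tin to the crowded C9–palladium centre may stall the reaction at 11, with protodestannylation and stannane homocoupling taking over. Fallback: from 9, the linker is made by carbonyl olefination instead of cross-coupling. Methoxycarbonylation (Pd(OAc)2, dppp, CO, MeOH, Et3N, DMF) gives methyl (4aS,8aS)-2,5,5,8a-tetramethyl-3,4,4a,5,6,7,8,8a-octahydronaphthalene-1-carboxylate F4. Reduction with iBu2AlH gives [(4aS,8aS)-2,5,5,8a-tetramethyl-3,4,4a,5,6,7,8,8a-octahydronaphthalen-1-yl]methanol F5, and MnO2 oxidation gives (4aS,8aS)-2,5,5,8a-tetramethyl-3,4,4a,5,6,7,8,8a-octahydronaphthalene-1-carbaldehyde F6. McMurry coupling of F6 with low-valent titanium from TiCl4 and Zn (THF, reflux) returns to the route at 12.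

**Step 6.** Incomplete reduction is likely if diimide disproportionates faster than it reaches the C11=C11' bond, which is shielded on both sides by C10 and the C8 methyl; forcing the reduction with a hydrogenation catalyst would risk alkene migration. Fallback: from 9, the bridge is built at the saturated oxidation level. Stille coupling with tributyl(vinyl)stannane (Pd(PPh3)4, CuCl, LiCl, DMSO) gives (4aS,8aS)-1-ethenyl-2,5,5,8a-tetramethyl-3,4,4a,5,6,7,8,8a-octahydronaphthalene F7. Hydroboration of the terminal vinyl carbon with 9-BBN gives 9-{2-[(4aS,8aS)-2,5,5,8a-tetramethyl-3,4,4a,5,6,7,8,8a-octahydronaphthalen-1-yl]ethyl}-9-borabicyclo[3.3.1]nonane F8. B-alkyl Suzuki–Miyaura coupling of F8 with a second equivalent of 9 (Pd(dppf)Cl2, K3PO4, DMF/THF/H2O, 60 °C) arrives directly at 13.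

## Further compounds

F1 | step 3 | (5R,6S)-5-(2-bromopropan-2-yl)-2,6-dimethyl-6-[2-(phenylsulfonyl)prop-2-en-1-yl]cyclohex-2-en-1-one | O=C1C(C)=CC[C@@H](C(C)(C)Br)[C@]1(C)CC(=C)S(=O)(=O)c1ccccc1
F2 | step 2 | (5S,6S)-6-(2-bromoprop-2-en-1-yl)-2,6-dimethyl-5-(prop-1-en-2-yl)cyclohex-2-en-1-one | O=C1C(C)=CC[C@@H](C(C)=C)[C@]1(C)CC(Br)=C
F3 | step 4 | (2R,4aS,8aS)-2,5,5,8a-tetramethyloctahydronaphthalen-1(2H)-one | O=C1[C@H](C)CC[C@H]2C(C)(C)CCC[C@]12C
F4 | step 5 | methyl (4aS,8aS)-2,5,5,8a-tetramethyl-3,4,4a,5,6,7,8,8a-octahydronaphthalene-1-carboxylate | CC1=C(C(=O)OC)[C@@]2(C)CCCC(C)(C)[C@@H]2CC1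
F5 | step 5 | [(4aS,8aS)-2,5,5,8a-tetramethyl-3,4,4a,5,6,7,8,8a-octahydronaphthalen-1-yl]methanol | CC1=C(CO)[C@@]2(C)CCCC(C)(C)[C@@H]2CC1
F6 | step 5 | (4aS,8aS)-2,5,5,8a-tetramethyl-3,4,4a,5,6,7,8,8a-octahydronaphthalene-1-carbaldehyde | CC1=C(C=O)[C@@]2(C)CCCC(C)(C)[C@@H]2CC1
F7 | step 6 | (4aS,8aS)-1-ethenyl-2,5,5,8a-tetramethyl-3,4,4a,5,6,7,8,8a-octahydronaphthalene | CC1=C(C=C)[C@@]2(C)CCCC(C)(C)[C@@H]2CC1
F8 | step 6 | 9-{2-[(4aS,8aS)-2,5,5,8a-tetramethyl-3,4,4a,5,6,7,8,8a-octahydronaphthalen-1-yl]ethyl}-9-borabicyclo[3.3.1]nonane | CC1=C(CCB2C3CCCC2CCC3)[C@@]2(C)CCCC(C)(C)[C@@H]2CC1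
A1 | alternative 1 | 1,2-bis{2,5,5-trimethyl-8a-[(2S)-2-(methoxymethyl)pyrrolidine-1-carbonyl]-3,5,6,7,8,8a-hexahydronaphthalen-1-yl}ethane | C(CC1=C(C)CC=C2C(C)(C)CCC[C@]12C(=O)N1CCC[C@H]1COC)C1=C(C)CC=C2C(C)(C)CCC[C@]12C(=O)N1CCC[C@H]1COC
A2 | alternative 1 | 1,2-bis{3-(5-chloro-2-methylpentan-2-yl)-2-[(2S)-2-(methoxymethyl)pyrrolidine-1-carbonyl]-6-methylphenyl}ethane | C(Cc1c(C)ccc(C(C)(C)CCCCl)c1C(=O)N1CCC[C@H]1COC)c1c(C)ccc(C(C)(C)CCCCl)c1C(=O)N1CCC[C@H]1COC
A3 | alternative 2 | 1,2-bis(trans-5,5,8a-trimethyl-2-oxodecahydronaphthalen-1-yl)ethane | C(C[C@H]1C(=O)CC[C@H]2C(C)(C)CCC[C@]12C)[C@H]1C(=O)CC[C@H]2C(C)(C)CCC[C@]12C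
A4 | alternative 2 | 1,8-diiodo-3,6-bis(1,3,3-trimethyl-2-methylidenecyclohexyl)octane-2,7-dione (configuration as in the SMILES) | C(C[C@@H](C(=O)CI)[C@@]1(C)CCCC(C)(C)C1=C)[C@@H](C(=O)CI)[C@@]1(C)CCCC(C)(C)C1=C
A5 | alternative 3 | cis-fused 2,5,5,8a-tetramethyl-4a,5,8,8a-tetrahydronaphthalene-1,4-dione | O=C1C(C)=CC(=O)[C@@H]2C(C)(C)C=CC[C@]12C
A6 | alternative 3 | 4-methylpenta-1,3-diene | CC(C)=CC=C
A7 | alternative 3 | 2,6-dimethyl-1,4-benzoquinone | CC1=CC(=O)C=C(C)C1=O
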